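Everything rests on building flavanone ring A (C4a, C5, C6, C7, C8, C8a) last, onto an enantiopure 2-aryl-2,3-dihydropyran-4-one whose C5=C6 bond becomes C4a–C8a. The 5-hydroxy, 6-aryl, 7-oxy sequence of that ring is the pattern a vinylketene and an aryl siloxyalkyne produce. Visible-light Wolff rearrangement of (S)-diazoketone 9 beside the flavone-bearing siloxyalkyne 20 makes four C–C bonds and ring A in one neutral operation. The alkyne–aryl bond simply becomes the crowded C6–C3' axis, and C2 is never exposed to acid or base. C2 stems from a catalytic asymmetric aldol–cyclisation, and the silyl and benzyl groups leave under buffered or neutral conditions.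

Key step: step 11

Assumption: rotation about the C6–C3' axis (ortho groups OH, OH, OMe, H) is taken to be fast at room temperature in the target, so C2 is the only stereogenic element to control.

Step 1
Reactants: 1 methyl 2,4-dioxopentanoate
Product: 2 methyl (2Z)-2,4-bis(trimethylsilyloxy)penta-2,4-dienoate
Conditions: Me3SiOTf (2.2 equiv), Et3N (2.6 equiv), Et2O, 0 °C to rt; salt layer separated, bulb-to-bulb distillation
Reagents that add atoms: trimethylsilyl trifluoromethanesulfonate C[Si](C)(C)OS(=O)(=O)C(F)(F)F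
Why: Double silyl enol ether formation by soft enolisation, as practised on acetylacetone: whichever oxygen of the enolised 1,3-dicarbonyl unit is silylated first, the second silylation takes a proton from the terminal methyl group and so converges on the same 2,4-bis(silyloxy)diene, whose double-bond geometry does not matter because it is lost in step 2.

Step 2
Reactants: 2 methyl (2Z)-2,4-bis(trimethylsilyloxy)penta-2,4-dienoate; 3 4-methoxybenzaldehyde
Product: 5 methyl (2S)-2-(4-methoxyphenyl)-4-oxo-3,4-dihydro-2H-pyran-6-carboxylate, via silylated aldol adduct 4 (not isolated)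
Conditions: Ti(OiPr)4 (10 mol %), (S)-BINOL (10 mol %), 4 Å MS, THF, −20 °C to rt; then CF3CO2H, CH2Cl2, 0 °C, short contact
Reagents that add atoms: none
Why: Catalytic asymmetric Mukaiyama aldol–cyclisation, the stepwise form of the hetero-Diels–Alder reaction known for bis(silyloxy)dienes of 1,3-diketones and for 1-alkoxy-3-silyloxydienes with aromatic aldehydes: the complex of Ti(OiPr)4 and BINOL shields one face of the bound aldehyde so that the diene CH2 terminus attacks the Si face and sets C2 as S (the sense expected for (S)-BINOL from related additions to aromatic aldehydes, the antipodal ligand being used should the assay show the opposite), and brief cold acid closes the ring by oxa-Michael addition and loss of the silyloxy group.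

Step 3
Reactants: 5 methyl (2S)-2-(4-methoxyphenyl)-4-oxo-3,4-dihydro-2H-pyran-6-carboxylate
Product: 7 (2S)-2-(4-methoxyphenyl)-4-oxo-3,4-dihydro-2H-pyran-6-carboxylic acid, via trimethylstannyl ester 6 (not isolated)
Conditions: Me3SnOH (3 equiv), ClCH2CH2Cl, 60 °C; then cold 0.5 M aq HCl wash
Reagents that add atoms: trimethyltin hydroxide C[Sn](C)(C)O
Why: Mild ester hydrolysis with trimethyltin hydroxide: tin-bound hydroxide attacks the activated α-alkoxyacrylate ester carbonyl under essentially neutral conditions, so the C3 enolate, whose E1cB expulsion of O1 would open the ring and racemise C2 under an alkali hydroxide, is not formed.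

Step 4
Reactants: 7 (2S)-2-(4-methoxyphenyl)-4-oxo-3,4-dihydro-2H-pyran-6-carboxylic acid
Product: 9 (2S)-6-(2-diazoacetyl)-2-(4-methoxyphenyl)-2,3-dihydro-4H-pyran-4-one, via acid chloride 8 (not isolated)
Conditions: Me2C=C(Cl)NMe2 (1.1 equiv), CH2Cl2, 0 °C; solution added to CH2N2 (3 equiv), Et2O, −10 °C, 30 min; AcOH quench
Reagents that add atoms: diazomethane C=[N+]=[N-]; 1-chloro-N,N,2-trimethylprop-1-en-1-amine CC(C)=C(Cl)N(C)C (chlorine of 8 only)
Why: Acylation of diazomethane by an acid chloride (first stage of the Arndt–Eistert sequence), the chloride being made with an α-chloroenamine so that neither HCl nor base meets C2; acylation at −10 °C should far outrun dipolar cycloaddition to the trisubstituted, oxygen-bearing C5=C6 bond, as it does with chromone-2-carbonyl chlorides, and the surplus diazomethane is destroyed at once.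

Step 5
Reactants: 10 3-bromo-4-methoxybenzoic acid
Product: 11 3-bromo-4-methoxybenzoyl chloride
Conditions: (COCl)2 (1.3 equiv), DMF (cat.), CH2Cl2, 0 °C to rt; evaporation
Reagents that add atoms: oxalyl chloride ClC(=O)C(=O)Cl
Why: Standard acid chloride formation through the Vilsmeier-type chloroiminium species generated from DMF, to which the aryl bromide and the methyl ether are inert.

Step 6
Reactants: 12 2',4',6'-trihydroxyacetophenone; 11 3-bromo-4-methoxybenzoyl chloride
Product: 14 2-(3-bromo-4-methoxyphenyl)-5,7-dihydroxy-4H-chromen-4-one, via 1,3-diketone 13 (not isolated)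
Conditions: 12, LiN(SiMe3)2 (5 equiv), THF, −78 to −10 °C; 11, −78 °C to rt; aq HCl; crude 13, H2SO4 (cat.), AcOH, 100 °C
Reagents that add atoms: none
Why: C-acylation of the fully lithiated acetophenone (a direct counterpart of the Baker–Venkataraman route, known for this polyhydroxyacetophenone) gives diketone 13 without phenol protection, and acid-catalysed cyclodehydration through the 2'-hydroxyl closes the chromone ring, the strong acid being harmless here because no stereocentre is present yet.

Step 7
Reactants: 14 2-(3-bromo-4-methoxyphenyl)-5,7-dihydroxy-4H-chromen-4-one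
Product: 15 5,7-bis(benzyloxy)-2-(3-bromo-4-methoxyphenyl)-4H-chromen-4-one
Conditions: BnBr (3 equiv), K2CO3 (4 equiv), Bu4NI (cat.), DMF, 70 °C
Reagents that add atoms: benzyl bromide BrCc1ccccc1
Why: Williamson ether synthesis, forced with excess halide and heat so that the chelated 5-hydroxyl also reacts; benzyl ethers are preferred to acetal groups because they withstand strong base, silyl triflate and light and later leave by neutral hydrogenolysis, whereas acidic acetal cleavage would risk ionising the 4-methoxybenzylic C2–O1 bond of the flavanone.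

Step 8
Reactants: 15 5,7-bis(benzyloxy)-2-(3-bromo-4-methoxyphenyl)-4H-chromen-4-one
Product: 16 5,7-bis(benzyloxy)-2-{4-methoxy-3-[(trimethylsilyl)ethynyl]phenyl}-4H-chromen-4-one
Conditions: Me3SiC≡CH (1.5 equiv), PdCl2(PhCN)2 (3 mol %), P(t-Bu)3·HBF4 (6 mol %), CuI (2 mol %), i-Pr2NH, dioxane, rt to 50 °C
Reagents that add atoms: ethynyltrimethylsilane C#C[Si](C)(C)C
Why: Sonogashira coupling, in which the bulky electron-rich phosphine lets zerovalent palladium insert into the electron-rich ortho-methoxy aryl bromide near room temperature while flavone and benzyl ethers stay spectators.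

Step 9
Reactants: 16 5,7-bis(benzyloxy)-2-{4-methoxy-3-[(trimethylsilyl)ethynyl]phenyl}-4H-chromen-4-one
Product: 17 5,7-bis(benzyloxy)-2-(3-ethynyl-4-methoxyphenyl)-4H-chromen-4-one
Conditions: K2CO3 (0.2 equiv), MeOH–CH2Cl2, rt
Reagents that add atoms: none
Why: Base-catalysed methanolysis of the alkynyl C–Si bond (protodesilylation), mild enough to leave the chromone ring closed.

Step 10
Reactants: 17 5,7-bis(benzyloxy)-2-(3-ethynyl-4-methoxyphenyl)-4H-chromen-4-one
Product: 20 5,7-bis(benzyloxy)-2-{4-methoxy-3-[(triisopropylsilyloxy)ethynyl]phenyl}-4H-chromen-4-one, via lithium acetylide 18 (not isolated), via lithium ynolate 19 (not isolated)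
Conditions: LiN(SiMe3)2 (1.1 equiv), THF, −78 °C; t-BuOOLi (1.1 equiv, from t-BuOOH and LiN(SiMe3)2, THF, −78 °C), −78 to 0 °C; i-Pr3SiOTf (1.3 equiv), −78 to 0 °C; aq NaHCO3, quick filtration through Et3N-deactivated silica
Reagents that add atoms: tert-butyl hydroperoxide CC(C)(C)OO (one oxygen, delivered as its lithium salt); triisopropylsilyl trifluoromethanesulfonate CC(C)[Si](OS(=O)(=O)C(F)(F)F)(C(C)C)C(C)C; lithium bis(trimethylsilyl)amide [Li]N([Si](C)(C)C)[Si](C)(C)C (lithium of 18 and 19 only)
Why: Known one-flask route from terminal alkynes to siloxyalkynes, in which the lithium acetylide attacks the peroxide oxygen of t-BuOOLi and expels tert-butoxide to give the lithium ynolate, which the bulky silyl triflate captures on oxygen rather than carbon; a non-nucleophilic amide base replaces butyllithium, and the 5,7-dialkoxyflavone, a vinylogous ester fully substituted at C2 and shielded at C4 by the peri benzyloxy group, should be a poor acceptor for both anions below 0 °C.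

Step 11
Reactants: 9 (2S)-6-(2-diazoacetyl)-2-(4-methoxyphenyl)-2,3-dihydro-4H-pyran-4-one; 20 5,7-bis(benzyloxy)-2-{4-methoxy-3-[(triisopropylsilyloxy)ethynyl]phenyl}-4H-chromen-4-one
Product: 25 (2S)-6-{5-[5,7-bis(benzyloxy)-4-oxo-4H-chromen-2-yl]-2-methoxyphenyl}-5-hydroxy-2-(4-methoxyphenyl)-7-(triisopropylsilyloxy)chroman-4-one, via vinylketene 21 (not isolated), via pyranylcyclobutenone 22 (not isolated), via dienylketene 23 (not isolated), via cyclohexadienone 24 (not isolated)
Conditions: 20 (1 equiv), 9 (1.3 equiv, in portions), degassed PhMe, 440 nm LED, 20 °C until N2 evolution stops; then 100 °C in the dark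
Reagents that add atoms: none
Why: Light taken up by the weak long-wavelength band of 9 (the flavone and the product are transparent there) expels N2, pyranone C6 shifts to the carbene carbon (Wolff rearrangement, C8–C8a) and the C=C=O unit of vinylketene 21 adds the electron-rich alkyne in a [2+2] cycloaddition (C5–C6 and C7–C8) to give cyclobutenone 22. On warming, 22 opens by reversible four-electron conrotatory cleavage of the old C5–C8 bond to dienylketene 23, ring A closes by six-electron disrotatory electrocyclisation of the ketene carbon onto pyranone C5 (C4a–C5), and enolisation of 24 gives the chelated phenol. This is the photochemical Wolff variant of the Danheiser benzannulation, established for vinyl and aryl diazomethyl ketones with triisopropylsiloxyalkynes, run with the equally known visible-light Wolff rearrangement of diazoketones. No lasting stereocentre is formed, since the sp3 carbons of 22 and 24 are erased by ring opening and tautomerisation, and C2 lies outside the reacting π system and meets neither acid nor base. The step needs regioselectivity in the [2+2] event, secured by polarisation because the nucleophilic aryl-bearing alkyne carbon attacks the ketene carbonyl carbon and so places the aryl group between the new hydroxyl and the silyloxy group; it also needs closure on C5 alone, secured by ring geometry because the exocyclic ketene arm lies cis to C5–H and trans to C4, which rules out cyclisation through the C4 oxygen. Portionwise addition of 9 keeps the ketene dilute and should limit its dimerisation and the acylation of the product phenol.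

Step 12
Reactants: 25 (2S)-6-{5-[5,7-bis(benzyloxy)-4-oxo-4H-chromen-2-yl]-2-methoxyphenyl}-5-hydroxy-2-(4-methoxyphenyl)-7-(triisopropylsilyloxy)chroman-4-one
Product: 26 (2S)-6-{5-[5,7-bis(benzyloxy)-4-oxo-4H-chromen-2-yl]-2-methoxyphenyl}-5,7-dihydroxy-2-(4-methoxyphenyl)chroman-4-one
Conditions: Bu4NF (1.2 equiv), AcOH (1.5 equiv), THF, 0 °C
Reagents that add atoms: none
Why: Fluoride-induced cleavage of a phenolic silyl ether, fast at 0 °C because the 7-oxygen is para to the carbonyl-bearing C4a and thus a good leaving group, with the acetic acid buffer protonating the phenoxide at once and so blocking the retro-oxa-Michael opening to the chalcone that would racemise C2.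

Step 13
Reactants: 26 (2S)-6-{5-[5,7-bis(benzyloxy)-4-oxo-4H-chromen-2-yl]-2-methoxyphenyl}-5,7-dihydroxy-2-(4-methoxyphenyl)chroman-4-one
Product: 27 (2S)-6-[5-(5,7-dihydroxy-4-oxo-4H-chromen-2-yl)-2-methoxyphenyl]-5,7-dihydroxy-2-(4-methoxyphenyl)chroman-4-one (CNP0081547.1)
Conditions: H2 (1 atm), Pd/C (10 wt %), THF–MeOH, rt; stopped after uptake of two equivalents, filtration
Reagents that add atoms: none
Why: Catalytic hydrogenolysis of benzyl aryl ethers under neutral conditions, routinely compatible with the flavone C2=C3 bond, the chelated flavanone carbonyl and the cyclic C2–O1 bond when hydrogen uptake is monitored, and free of any pathway that could epimerise C2.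

Compound list
1 | methyl 2,4-dioxopentanoate | CC(=O)CC(=O)C(=O)OC | starting material
2 | methyl (2Z)-2,4-bis(trimethylsilyloxy)penta-2,4-dienoate | C=C(O[Si](C)(C)C)/C=C(\O[Si](C)(C)C)C(=O)OC | intermediate
3 | 4-methoxybenzaldehyde | COc1ccc(C=O)cc1 | starting material
4 | methyl (2Z,6S)-6-(4-methoxyphenyl)-4-oxo-2,6-bis(trimethylsilyloxy)hex-2-enoate (formed in the flask) | COc1ccc(cc1)[C@@H](O[Si](C)(C)C)CC(=O)/C=C(\O[Si](C)(C)C)C(=O)OC | intermediate
5 | methyl (2S)-2-(4-methoxyphenyl)-4-oxo-3,4-dihydro-2H-pyran-6-carboxylate | COc1ccc(cc1)[C@@H]1CC(=O)C=C(O1)C(=O)OC | intermediate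
6 | trimethylstannyl (2S)-2-(4-methoxyphenyl)-4-oxo-3,4-dihydro-2H-pyran-6-carboxylate (formed in the flask) | COc1ccc(cc1)[C@@H]1CC(=O)C=C(O1)C(=O)O[Sn](C)(C)C | intermediate
7 | (2S)-2-(4-methoxyphenyl)-4-oxo-3,4-dihydro-2H-pyran-6-carboxylic acid | COc1ccc(cc1)[C@@H]1CC(=O)C=C(O1)C(=O)O | intermediate
8 | (2S)-2-(4-methoxyphenyl)-4-oxo-3,4-dihydro-2H-pyran-6-carbonyl chloride (formed in the flask) | COc1ccc(cc1)[C@@H]1CC(=O)C=C(O1)C(=O)Cl | intermediate
9 | (2S)-6-(2-diazoacetyl)-2-(4-methoxyphenyl)-2,3-dihydro-4H-pyran-4-one | COc1ccc(cc1)[C@@H]1CC(=O)C=C(O1)C(=O)C=[N+]=[N-] | intermediate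
10 | 3-bromo-4-methoxybenzoic acid | COc1ccc(cc1Br)C(O)=O | starting material
11 | 3-bromo-4-methoxybenzoyl chloride | COc1ccc(cc1Br)C(Cl)=O | intermediate
12 | 2',4',6'-trihydroxyacetophenone | CC(=O)c1c(O)cc(O)cc1O | starting material
13 | 1-(3-bromo-4-methoxyphenyl)-3-(2,4,6-trihydroxyphenyl)propane-1,3-dione (carried on crude) | COc1ccc(cc1Br)C(=O)CC(=O)c1c(O)cc(O)cc1O | intermediate
14 | 2-(3-bromo-4-methoxyphenyl)-5,7-dihydroxy-4H-chromen-4-one | COc1ccc(cc1Br)-c1cc(=O)c2c(O)cc(O)cc2o1 | intermediate
15 | 5,7-bis(benzyloxy)-2-(3-bromo-4-methoxyphenyl)-4H-chromen-4-one | COc1ccc(cc1Br)-c1cc(=O)c2c(OCc3ccccc3)cc(OCc3ccccc3)cc2o1 | intermediate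
16 | 5,7-bis(benzyloxy)-2-{4-methoxy-3-[(trimethylsilyl)ethynyl]phenyl}-4H-chromen-4-one | COc1ccc(cc1C#C[Si](C)(C)C)-c1cc(=O)c2c(OCc3ccccc3)cc(OCc3ccccc3)cc2o1 | intermediate
17 | 5,7-bis(benzyloxy)-2-(3-ethynyl-4-methoxyphenyl)-4H-chromen-4-one | COc1ccc(cc1C#C)-c1cc(=O)c2c(OCc3ccccc3)cc(OCc3ccccc3)cc2o1 | intermediate
18 | lithium acetylide of 17 (formed in the flask) | COc1ccc(cc1C#C[Li])-c1cc(=O)c2c(OCc3ccccc3)cc(OCc3ccccc3)cc2o1 | intermediate
19 | lithium ynolate, aryl–C≡C–OLi (formed in the flask) | COc1ccc(cc1C#CO[Li])-c1cc(=O)c2c(OCc3ccccc3)cc(OCc3ccccc3)cc2o1 | intermediate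
20 | 5,7-bis(benzyloxy)-2-{4-methoxy-3-[(triisopropylsilyloxy)ethynyl]phenyl}-4H-chromen-4-one | COc1ccc(cc1C#CO[Si](C(C)C)(C(C)C)C(C)C)-c1cc(=O)c2c(OCc3ccccc3)cc(OCc3ccccc3)cc2o1 | intermediate
21 | [(2S)-2-(4-methoxyphenyl)-4-oxo-3,4-dihydro-2H-pyran-6-yl]ketene (formed in the flask) | COc1ccc(cc1)[C@@H]1CC(=O)C=C(O1)C=C=O | intermediate
22 | 2-aryl-4-[(2S)-2-(4-methoxyphenyl)-4-oxo-3,4-dihydro-2H-pyran-6-yl]-3-(triisopropylsilyloxy)cyclobut-2-en-1-one, aryl = flavone ring B, both epimers at the ring sp3 carbon (formed in the flask) | COc1ccc(cc1)[C@@H]1CC(=O)C=C(O1)C1C(=O)C(=C1O[Si](C(C)C)(C(C)C)C(C)C)c1cc(ccc1OC)-c1cc(=O)c2c(OCc3ccccc3)cc(OCc3ccccc3)cc2o1 | intermediate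
23 | 2-aryl-4-[(2S)-pyranonyl]-3-(triisopropylsilyloxy)buta-1,3-dien-1-one, pyranonyl group cis to the ketene arm (formed in the flask) | COc1ccc(cc1)[C@@H]1CC(=O)C=C(O1)/C=C(/O[Si](C(C)C)(C(C)C)C(C)C)C(=C=O)c1cc(ccc1OC)-c1cc(=O)c2c(OCc3ccccc3)cc(OCc3ccccc3)cc2o1 | intermediate
24 | cyclohexa-2,4-dienone tautomer of 25, hydrogen on C4a, both C4a epimers (formed in the flask) | COc1ccc(cc1)[C@@H]1CC(=O)C2C(=O)C(=C(O[Si](C(C)C)(C(C)C)C(C)C)C=C2O1)c1cc(ccc1OC)-c1cc(=O)c2c(OCc3ccccc3)cc(OCc3ccccc3)cc2o1 | intermediate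
25 | (2S)-6-{5-[5,7-bis(benzyloxy)-4-oxo-4H-chromen-2-yl]-2-methoxyphenyl}-5-hydroxy-2-(4-methoxyphenyl)-7-(triisopropylsilyloxy)chroman-4-one | COc1ccc([C@@H]2CC(=O)c3c(cc(O[Si](C(C)C)(C(C)C)C(C)C)c(-c4cc(-c5cc(=O)c6c(OCc7ccccc7)cc(OCc7ccccc7)cc6o5)ccc4OC)c3O)O2)cc1 | intermediate
26 | (2S)-6-{5-[5,7-bis(benzyloxy)-4-oxo-4H-chromen-2-yl]-2-methoxyphenyl}-5,7-dihydroxy-2-(4-methoxyphenyl)chroman-4-one | COc1ccc([C@@H]2CC(=O)c3c(cc(O)c(-c4cc(-c5cc(=O)c6c(OCc7ccccc7)cc(OCc7ccccc7)cc6o5)ccc4OC)c3O)O2)cc1 | intermediate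
27 | (2S)-6-[5-(5,7-dihydroxy-4-oxo-4H-chromen-2-yl)-2-methoxyphenyl]-5,7-dihydroxy-2-(4-methoxyphenyl)chroman-4-one (CNP0081547.1) | COc1ccc([C@@H]2CC(=O)c3c(cc(O)c(-c4cc(-c5cc(=O)c6c(O)cc(O)cc6o5)ccc4OC)c3O)O2)cc1 | target

Total step count: 13. Longest linear sequence: 9 steps (steps 5 to 13, from 10). The pyranone branch (steps 1 to 4) joins at step 11.

Steps most likely to fail

1. Step 11.
- What may go wrong: capture of the short-lived ketene by the hindered, aryl-conjugated alkyne may lose out to ketene dimerisation or to acylation of the newly formed phenol. Energy transfer from the excited diazoketone to the enone or flavone chromophores may also divert material.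
- Fallback (sets out from 9, comes back at 25): light and cycloaddition are separated. Diazoketone 9 is irradiated alone in wet THF, where water traps 21 as 2-[(2S)-2-(4-methoxyphenyl)-4-oxo-3,4-dihydro-2H-pyran-6-yl]acetic acid F1. 1-Chloro-N,N,2-trimethylprop-1-en-1-amine converts it into 2-[(2S)-2-(4-methoxyphenyl)-4-oxo-3,4-dihydro-2H-pyran-6-yl]acetyl chloride F2. Slow addition of i-Pr2NEt to F2 and 20 in toluene in the dark regenerates 21 by dehydrochlorination, at a rate set by the addition and always beside a large excess of alkyne. Warming then carries 22, 23 and 24 on to 25.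

2. Step 10.
- What may go wrong: addition of the acetylide or the peroxide anion to the flavone carbonyl or to C2, incomplete oxygen transfer, silylation on carbon instead of oxygen, or hydrolysis of the siloxyalkyne during purification.
- Fallback (sets out from 15, comes back at 20): the siloxyalkyne is reached without any strong nucleophile.
 - Hydroxycarbonylation of 15 (Pd(OAc)2, Xantphos, CO, Et3N, H2O, dioxane, 90 °C) gives 5-[5,7-bis(benzyloxy)-4-oxo-4H-chromen-2-yl]-2-methoxybenzoic acid F3.
 - Oxalyl chloride gives 5-[5,7-bis(benzyloxy)-4-oxo-4H-chromen-2-yl]-2-methoxybenzoyl chloride F4.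
 - Diazomethane gives 5,7-bis(benzyloxy)-2-[3-(2-diazoacetyl)-4-methoxyphenyl]-4H-chromen-4-one F5.
 - i-Pr3SiOTf and i-Pr2NEt in Et2O–CH2Cl2 silylate the diazo carbon to give 5,7-bis(benzyloxy)-2-{3-[2-diazo-2-(triisopropylsilyl)acetyl]-4-methoxyphenyl}-4H-chromen-4-one F6.
 - F6 is known, for aryl ketones of this type, to pass at or slightly above room temperature into the aryl siloxyalkyne by a 1,3-shift of silicon from carbon to oxygen, loss of N2 and a 1,2-aryl shift. Here that delivers 20.

3. Step 2.
- What may go wrong: the ester lowers the nucleophilicity of the diene terminus and the electron-rich aldehyde is a weak electrophile. Turnover may therefore be slow, and an uncatalysed or silyl-cation-catalysed background reaction may erode facial selectivity.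
- Fallback (sets out from 3, comes back at 5): the stereocentre and the diketoester are made in separate, well-tried operations.
 - Aldehyde 3 and 2-(trimethylsilyloxy)propene undergo a Mukaiyama aldol reaction under SiCl4 with a catalytic chiral BINAM-derived bisphosphoramide (the enantiomer that directs Si-face attack) to give (4S)-4-hydroxy-4-(4-methoxyphenyl)butan-2-one F7.
 - t-BuMe2SiCl and imidazole give (4S)-4-(tert-butyldimethylsilyloxy)-4-(4-methoxyphenyl)butan-2-one F8.
 - Kinetic deprotonation of the methyl group (LiN(SiMe3)2, THF, −78 °C) and Claisen condensation with dimethyl oxalate give methyl (6S)-6-(tert-butyldimethylsilyloxy)-6-(4-methoxyphenyl)-2,4-dioxohexanoate F9.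
 - HF·pyridine in THF frees methyl (6S)-6-hydroxy-6-(4-methoxyphenyl)-2,4-dioxohexanoate F10, which a trace of CF3CO2H at 0 °C cyclodehydrates to 5.

Further compounds
F1 | step 11 | 2-[(2S)-2-(4-methoxyphenyl)-4-oxo-3,4-dihydro-2H-pyran-6-yl]acetic acid | COc1ccc(cc1)[C@@H]1CC(=O)C=C(O1)CC(O)=O
F2 | step 11 | 2-[(2S)-2-(4-methoxyphenyl)-4-oxo-3,4-dihydro-2H-pyran-6-yl]acetyl chloride | COc1ccc(cc1)[C@@H]1CC(=O)C=C(O1)CC(Cl)=O
F3 | step 10 | 5-[5,7-bis(benzyloxy)-4-oxo-4H-chromen-2-yl]-2-methoxybenzoic acid | COc1ccc(cc1C(O)=O)-c1cc(=O)c2c(OCc3ccccc3)cc(OCc3ccccc3)cc2o1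
F4 | step 10 | 5-[5,7-bis(benzyloxy)-4-oxo-4H-chromen-2-yl]-2-methoxybenzoyl chloride | COc1ccc(cc1C(Cl)=O)-c1cc(=O)c2c(OCc3ccccc3)cc(OCc3ccccc3)cc2o1
F5 | step 10 | 5,7-bis(benzyloxy)-2-[3-(2-diazoacetyl)-4-methoxyphenyl]-4H-chromen-4-one | COc1ccc(cc1C(=O)C=[N+]=[N-])-c1cc(=O)c2c(OCc3ccccc3)cc(OCc3ccccc3)cc2o1
F6 | step 10 | 5,7-bis(benzyloxy)-2-{3-[2-diazo-2-(triisopropylsilyl)acetyl]-4-methoxyphenyl}-4H-chromen-4-one | COc1ccc(cc1C(=O)C(=[N+]=[N-])[Si](C(C)C)(C(C)C)C(C)C)-c1cc(=O)c2c(OCc3ccccc3)cc(OCc3ccccc3)cc2o1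
F7 | step 2 | (4S)-4-hydroxy-4-(4-methoxyphenyl)butan-2-one | COc1ccc(cc1)[C@@H](O)CC(C)=O
F8 | step 2 | (4S)-4-(tert-butyldimethylsilyloxy)-4-(4-methoxyphenyl)butan-2-one | COc1ccc(cc1)[C@@H](O[Si](C)(C)C(C)(C)C)CC(C)=O
F9 | step 2 | methyl (6S)-6-(tert-butyldimethylsilyloxy)-6-(4-methoxyphenyl)-2,4-dioxohexanoate | COc1ccc(cc1)[C@@H](O[Si](C)(C)C(C)(C)C)CC(=O)CC(=O)C(=O)OC
F10 | step 2 | methyl (6S)-6-hydroxy-6-(4-methoxyphenyl)-2,4-dioxohexanoate | COc1ccc(cc1)[C@@H](O)CC(=O)CC(=O)C(=O)OC
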